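**Retrosynthetic overview**

1. The target is an epicatechin-(4β→8)-taxifolin dimer. The strategy rests on upper-unit C4: a benzylic methine bonded to C4a of the upper ring A and to C8 of the taxifolin ring A, and trans to the C3 hydroxyl on upper ring C.
2. Key disconnection C4–C4a (which also opens upper ring C): a trans C3–C4 oxirane whose C2 carries a 3,5-bis(benzyloxy)phenyl ether; the ortho carbon of that ether opens the oxirane at C4 with inversion.
3. The C2–O aryl ether comes from Mitsunobu inversion of the erythro epoxy alcohol; the oxirane comes from a matched Katsuki–Sharpless epoxidation of an (R,E)-allylic alcohol.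
4. The C4–C8(taxifolin) bond comes from Suzuki coupling of 8-iodo-penta-O-benzyl-taxifolin with an (R,E)-alkenylboronate made from 3,4-bis(benzyloxy)benzaldehyde.
5. Ring order: the taxifolin rings A, B and C, the upper catechol ring and the upper ring A (as the phenol) are brought in intact; upper ring C is the only ring formed (step 10); global hydrogenolysis is last.

Key step: step 10

Assumption: 3,4-bis(benzyloxy)benzaldehyde (5) and 3,5-bis(benzyloxy)phenol (14) are bought as such (the phenol is otherwise made from phloroglucinol by benzylation).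

Remark: flavan numbering (C2, C3, C4, C4a) is used for the carbons of the future upper unit. The descriptor of the oxirane carbon next to the carbinol changes from S in 13 to R in 15 only because substituent priorities change on etherification; the centre itself is not touched.

**Route**

Step 1
Reactants: 1 (+)-taxifolin
Product: 2 (2R,3R)-5,7-bis(benzyloxy)-2-[3,4-bis(benzyloxy)phenyl]-3-hydroxychroman-4-one
Conditions: BnBr (4.5 equiv), K2CO3, DMF, rt to 40 °C, Ar
Reagents that add atoms: benzyl bromide BrCc1ccccc1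
Why: Williamson O-benzylation of the four phenols under carbonate, which does not deprotonate the aliphatic 3-OH; early capping of the 4'-phenol closes the quinone-methide route to C2 epimerisation, so the (2R,3R) centres should be carried through unchanged.

Step 2
Reactants: 2 (2R,3R)-5,7-bis(benzyloxy)-2-[3,4-bis(benzyloxy)phenyl]-3-hydroxychroman-4-one
Product: 3 (2R,3R)-3,5,7-tris(benzyloxy)-2-[3,4-bis(benzyloxy)phenyl]chroman-4-one
Conditions: Ag2O, BnBr, Bu4NI (cat.), CH2Cl2, rt, dark
Reagents that add atoms: benzyl bromide BrCc1ccccc1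
Why: Silver-oxide-assisted (Purdie-type) Williamson benzylation of the neutral 3-hydroxyl avoids an enolate of the 4-ketone, so ring opening and C2/C3 epimerisation should not occur.

Step 3
Reactants: 3 (2R,3R)-3,5,7-tris(benzyloxy)-2-[3,4-bis(benzyloxy)phenyl]chroman-4-one
Product: 4 (2R,3R)-3,5,7-tris(benzyloxy)-2-[3,4-bis(benzyloxy)phenyl]-8-iodochroman-4-one
Conditions: NIS (1.05 equiv), CF3CO2H (cat.), MeCN–CH2Cl2, 0 °C to rt, dark
Reagents that add atoms: N-iodosuccinimide O=C1CCC(=O)N1I
Why: Electrophilic aromatic iodination of the most electron-rich ring; with O5 alkylated, C6 is flanked by two benzyloxy groups, so substitution should go to the less hindered C8 (ortho to O1 and O7, para to O5) and not to C6 or the catechol ring.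

Step 4
Reactants: 5 3,4-bis(benzyloxy)benzaldehyde
Product: 7 rac-1-[3,4-bis(benzyloxy)phenyl]prop-2-yn-1-yl acetate, via bromomagnesium alkoxide 6 (not isolated)
Conditions: HC≡CMgBr, THF, 0 °C; then Ac2O, 0 °C to rt
Reagents that add atoms: ethynylmagnesium bromide C#C[Mg]Br; acetic anhydride CC(=O)OC(C)=O
Why: Grignard 1,2-addition to the aldehyde followed by O-acylation of the magnesium alkoxide in the same pot; the product is racemic by design.

Step 5
Reactants: 7 rac-1-[3,4-bis(benzyloxy)phenyl]prop-2-yn-1-yl acetate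
Product: 8 (R)-1-[3,4-bis(benzyloxy)phenyl]prop-2-yn-1-ol
Conditions: Novozym 435 (immobilised Candida antarctica lipase B), n-BuOH (3 equiv), MTBE, 35 °C, stopped near 45% conversion
Reagents that add atoms: none
Why: Lipase-catalysed enantioselective transesterification (kinetic resolution; Kazlauskas rule with the aryl group as large and ethynyl as medium substituent) should deacylate only the (R)-acetate and so set the carbinol centre; the unreacted (S)-enantiomer of 7 is removed by chromatography.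

Step 6
Reactants: 8 (R)-1-[3,4-bis(benzyloxy)phenyl]prop-2-yn-1-ol
Product: 11 (R,E)-1-[3,4-bis(benzyloxy)phenyl]-3-(4,4,5,5-tetramethyl-1,3,2-dioxaborolan-2-yl)prop-2-en-1-ol, via propargylic borate ester 9 (not isolated), via alkenylboronate borate ester 10 (not isolated)
Conditions: pinacolborane (2.4 equiv), Et3N (10 mol%), CH2Cl2, rt (H2 evolution); then Cp2Zr(H)Cl (10 mol%), 40 °C; aq. NH4Cl work-up
Reagents that add atoms: pinacolborane CC1(C)OBOC1(C)C
Why: Zirconocene-hydride-catalysed syn, anti-Markovnikov hydroboration of the terminal alkyne should give only the E-alkenylboronate; the hydroxyl is masked in the flask as its borate ester by the first equivalent of pinacolborane and freed on aqueous work-up, and the carbinol centre is not involved.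

Step 7
Reactants: 4 (2R,3R)-3,5,7-tris(benzyloxy)-2-[3,4-bis(benzyloxy)phenyl]-8-iodochroman-4-one; 11 (R,E)-1-[3,4-bis(benzyloxy)phenyl]-3-(4,4,5,5-tetramethyl-1,3,2-dioxaborolan-2-yl)prop-2-en-1-ol
Product: 12 (2R,3R)-3,5,7-tris(benzyloxy)-2-[3,4-bis(benzyloxy)phenyl]-8-{(R,E)-3-[3,4-bis(benzyloxy)phenyl]-3-hydroxyprop-1-en-1-yl}chroman-4-one
Conditions: Pd(dppf)Cl2 (5 mol%), K3PO4 (3 equiv), THF–H2O (9:1), 45 °C, degassed
Reagents that add atoms: none
Why: Suzuki–Miyaura coupling (oxidative addition of zerovalent palladium to the C8–I bond, transmetalation with retention of alkene geometry, reductive elimination) forms the C8–C bond; the mild phosphate base at 45 °C should leave the enolisable 3-benzyloxy ketone and the carbinol centre untouched.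

Step 8
Reactants: 12 (2R,3R)-3,5,7-tris(benzyloxy)-2-[3,4-bis(benzyloxy)phenyl]-8-{(R,E)-3-[3,4-bis(benzyloxy)phenyl]-3-hydroxyprop-1-en-1-yl}chroman-4-one
Product: 13 (2R,3R)-3,5,7-tris(benzyloxy)-2-[3,4-bis(benzyloxy)phenyl]-8-[(2S,3S)-3-{(S)-[3,4-bis(benzyloxy)phenyl](hydroxy)methyl}oxiran-2-yl]chroman-4-one (erythro epoxy alcohol)
Conditions: Ti(OiPr)4 (20 mol%), L-(+)-diisopropyl tartrate (26 mol%), t-BuOOH (2 equiv, in decane), 4 Å MS, CH2Cl2, −20 °C; Na2SO4/H2O quench, Et3N-washed silica
Reagents that add atoms: tert-butyl hydroperoxide CC(C)(C)OO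
Why: Katsuki–Sharpless epoxidation in its matched sense: the L-(+)-tartrate complex delivers oxygen to the alkene face that makes the aryl-bearing oxirane carbon S, and the (R)-carbinol is the fast-reacting enantiomer that gives the erythro epoxy alcohol, so both new centres are set by the reagent reinforced by the carbinol; any (S)-carbinol diastereomer carried over from step 5 is mismatched and should lag behind.

Step 9
Reactants: 13 the erythro epoxy alcohol of step 8; 14 3,5-bis(benzyloxy)phenol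
Product: 15 (2R,3R)-3,5,7-tris(benzyloxy)-2-[3,4-bis(benzyloxy)phenyl]-8-[(2S,3R)-3-{(R)-[3,5-bis(benzyloxy)phenoxy][3,4-bis(benzyloxy)phenyl]methyl}oxiran-2-yl]chroman-4-one
Conditions: PPh3, DIAD, toluene, −10 °C to rt
Reagents that add atoms: none
Why: Mitsunobu etherification with a phenol (pKa about 9–10): SN2 displacement of the alkoxyphosphonium ion in non-polar toluene at low temperature should invert the carbinol carbon, converting the erythro alcohol into the threo aryl ether that maps onto the 2,3-cis relationship of the upper unit.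

Step 10
Reactants: 15 the threo epoxy aryl ether of step 9
Product: 16 (2R,3R)-3,5,7-tris(benzyloxy)-2-[3,4-bis(benzyloxy)phenyl]-8-{(2R,3R,4R)-5,7-bis(benzyloxy)-2-[3,4-bis(benzyloxy)phenyl]-3-hydroxychroman-4-yl}chroman-4-one
Conditions: BF3·OEt2 (1.1 equiv), CH2Cl2, −78 °C to −40 °C; Et3N then aq. NaHCO3 quench
Reagents that add atoms: none
Why: BF3 coordinates the oxirane oxygen, the C4–O bond (benzylic to the trioxygenated taxifolin ring A) lengthens, and the ortho carbon of the 3,5-bis(benzyloxy)phenyl ether attacks C4 from the side opposite the oxygen, after which the arenium ion loses a proton (intramolecular Friedel–Crafts epoxide–arene cyclisation). The closest known reaction type is the Lewis-acid-mediated cyclisation of aryl trans-3-arylglycidyl ethers to trans-4-arylchroman-3-ols. Upper ring C is closed in the 6-endo mode at the epoxide, both oxirane carbons ending up in the new pyran ring. The new stereocentre C4 is set by inversion of the (S)-configured oxirane carbon, which places the taxifolin aryl group trans to the C3 oxygen (4R), while C2 and C3 are carried in unchanged from the threo epoxy ether and give the 2,3-cis pattern. The step needs attack at C4 instead of C3 (5-exo) and by the phloroglucinol-type ring instead of the catechol ring: benzylic activation by the ring A oxygens, tempered by the conjugated C4 ketone so that the opening stays tight, directs the nucleophile to C4, and only the triply activated ether ring, whose two ortho carbons are equivalent, can reach C4 through a six-membered transition state.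

Step 11
Reactants: 16 the nona-O-benzyl dimer of step 10
Product: 17 (2R,3R)-2-(3,4-dihydroxyphenyl)-8-[(2R,3R,4R)-2-(3,4-dihydroxyphenyl)-3,5,7-trihydroxychroman-4-yl]-3,5,7-trihydroxychroman-4-one
Conditions: H2 (1 atm), Pd(OH)2 on carbon, THF–MeOH (1:1), rt; filtration, Sephadex LH-20
Reagents that add atoms: none
Why: Catalytic hydrogenolysis of the nine O-benzyl groups at room temperature; the vinylogous-ester-type aryl ketone, the pyran C–O bonds and the C4–C8 interflavan bond are inert under these conditions, and no stereocentre is touched.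

**Compound list**

1 | (+)-taxifolin, (2R,3R) | O=C1c2c(O)cc(O)cc2O[C@H](c2ccc(O)c(O)c2)[C@H]1O | starting material
2 | (2R,3R)-5,7-bis(benzyloxy)-2-[3,4-bis(benzyloxy)phenyl]-3-hydroxychroman-4-one | O=C1c2c(OCc5ccccc5)cc(OCc5ccccc5)cc2O[C@H](c2ccc(OCc5ccccc5)c(OCc5ccccc5)c2)[C@H]1O | intermediate
3 | (2R,3R)-3,5,7-tris(benzyloxy)-2-[3,4-bis(benzyloxy)phenyl]chroman-4-one | O=C1c2c(OCc5ccccc5)cc(OCc5ccccc5)cc2O[C@H](c2ccc(OCc5ccccc5)c(OCc5ccccc5)c2)[C@H]1OCc5ccccc5 | intermediate
4 | (2R,3R)-3,5,7-tris(benzyloxy)-2-[3,4-bis(benzyloxy)phenyl]-8-iodochroman-4-one | O=C1c2c(OCc5ccccc5)cc(OCc5ccccc5)c(I)c2O[C@H](c2ccc(OCc5ccccc5)c(OCc5ccccc5)c2)[C@H]1OCc5ccccc5 | intermediate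
5 | 3,4-bis(benzyloxy)benzaldehyde | O=Cc1ccc(OCc2ccccc2)c(OCc2ccccc2)c1 | starting material
6 | bromomagnesium 1-[3,4-bis(benzyloxy)phenyl]prop-2-yn-1-olate (racemic, not isolated) | C#CC(O[Mg]Br)c1ccc(OCc2ccccc2)c(OCc2ccccc2)c1 | intermediate
7 | rac-1-[3,4-bis(benzyloxy)phenyl]prop-2-yn-1-yl acetate | CC(=O)OC(C#C)c1ccc(OCc2ccccc2)c(OCc2ccccc2)c1 | intermediate
8 | (R)-1-[3,4-bis(benzyloxy)phenyl]prop-2-yn-1-ol | C#C[C@@H](O)c1ccc(OCc2ccccc2)c(OCc2ccccc2)c1 | intermediate
9 | (R)-2-({1-[3,4-bis(benzyloxy)phenyl]prop-2-yn-1-yl}oxy)-4,4,5,5-tetramethyl-1,3,2-dioxaborolane (not isolated) | C#C[C@@H](OB1OC(C)(C)C(C)(C)O1)c1ccc(OCc2ccccc2)c(OCc2ccccc2)c1 | intermediate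
10 | (R,E)-2-{3-[3,4-bis(benzyloxy)phenyl]-3-[(4,4,5,5-tetramethyl-1,3,2-dioxaborolan-2-yl)oxy]prop-1-en-1-yl}-4,4,5,5-tetramethyl-1,3,2-dioxaborolane (not isolated) | CC1(C)OB(/C=C/[C@@H](OB2OC(C)(C)C(C)(C)O2)c2ccc(OCc3ccccc3)c(OCc3ccccc3)c2)OC1(C)C | intermediate
11 | (R,E)-1-[3,4-bis(benzyloxy)phenyl]-3-(4,4,5,5-tetramethyl-1,3,2-dioxaborolan-2-yl)prop-2-en-1-ol | CC1(C)OB(/C=C/[C@@H](O)c2ccc(OCc3ccccc3)c(OCc3ccccc3)c2)OC1(C)C | intermediate
12 | (2R,3R)-3,5,7-tris(benzyloxy)-2-[3,4-bis(benzyloxy)phenyl]-8-{(R,E)-3-[3,4-bis(benzyloxy)phenyl]-3-hydroxyprop-1-en-1-yl}chroman-4-one | O=C1c2c(OCc5ccccc5)cc(OCc5ccccc5)c(/C=C/[C@@H](O)c3ccc(OCc5ccccc5)c(OCc5ccccc5)c3)c2O[C@H](c2ccc(OCc5ccccc5)c(OCc5ccccc5)c2)[C@H]1OCc5ccccc5 | intermediate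
13 | (2R,3R)-3,5,7-tris(benzyloxy)-2-[3,4-bis(benzyloxy)phenyl]-8-[(2S,3S)-3-{(S)-[3,4-bis(benzyloxy)phenyl](hydroxy)methyl}oxiran-2-yl]chroman-4-one | O=C1c2c(OCc5ccccc5)cc(OCc5ccccc5)c([C@@H]3O[C@H]3[C@@H](O)c4ccc(OCc5ccccc5)c(OCc5ccccc5)c4)c2O[C@H](c2ccc(OCc5ccccc5)c(OCc5ccccc5)c2)[C@H]1OCc5ccccc5 | intermediate
14 | 3,5-bis(benzyloxy)phenol | Oc1cc(OCc2ccccc2)cc(OCc2ccccc2)c1 | starting material
15 | (2R,3R)-3,5,7-tris(benzyloxy)-2-[3,4-bis(benzyloxy)phenyl]-8-[(2S,3R)-3-{(R)-[3,5-bis(benzyloxy)phenoxy][3,4-bis(benzyloxy)phenyl]methyl}oxiran-2-yl]chroman-4-one | O=C1c2c(OCc5ccccc5)cc(OCc5ccccc5)c([C@@H]3O[C@H]3[C@H](Oc4cc(OCc5ccccc5)cc(OCc5ccccc5)c4)c4ccc(OCc5ccccc5)c(OCc5ccccc5)c4)c2O[C@H](c2ccc(OCc5ccccc5)c(OCc5ccccc5)c2)[C@H]1OCc5ccccc5 | intermediate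
16 | (2R,3R)-3,5,7-tris(benzyloxy)-2-[3,4-bis(benzyloxy)phenyl]-8-{(2R,3R,4R)-5,7-bis(benzyloxy)-2-[3,4-bis(benzyloxy)phenyl]-3-hydroxychroman-4-yl}chroman-4-one | O=C1c2c(OCc5ccccc5)cc(OCc5ccccc5)c([C@H]3c4c(OCc5ccccc5)cc(OCc5ccccc5)cc4O[C@H](c4ccc(OCc5ccccc5)c(OCc5ccccc5)c4)[C@@H]3O)c2O[C@H](c2ccc(OCc5ccccc5)c(OCc5ccccc5)c2)[C@H]1OCc5ccccc5 | intermediate
17 | (2R,3R)-2-(3,4-dihydroxyphenyl)-8-[(2R,3R,4R)-2-(3,4-dihydroxyphenyl)-3,5,7-trihydroxychroman-4-yl]-3,5,7-trihydroxychroman-4-one | O=C1c2c(O)cc(O)c([C@H]3c4c(O)cc(O)cc4O[C@H](c4ccc(O)c(O)c4)[C@@H]3O)c2O[C@H](c2ccc(O)c(O)c2)[C@H]1O | target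

**Totals**

Total step count: 11.
Longest linear sequence: 8 steps (5 to 17 through steps 4–11; equally 1 to 17 through steps 1–3 and 7–11).

**The three steps most likely to fail**

Step 10 (key cyclisation). The activated oxirane may ionise fully and then suffer a 1,2-hydride shift to the benzyl ketone (Meinwald rearrangement). The Lewis acid may instead ionise the benzylic C2–O aryl ether. Either process erodes the invertive 6-endo pathway. Fallback, from 15 back to 16: the one-step Lewis-acid cyclisation is replaced by halide opening followed by silver-assisted alkylation. MgBr2·OEt2 in Et2O–CH2Cl2 at −30 °C should open the oxirane at its benzylic carbon to the bromohydrin (2R,3R)-3,5,7-tris(benzyloxy)-2-[3,4-bis(benzyloxy)phenyl]-8-{(1R,2S,3R)-1-bromo-3-[3,5-bis(benzyloxy)phenoxy]-3-[3,4-bis(benzyloxy)phenyl]-2-hydroxypropyl}chroman-4-one F1. AgOTf with 2,6-di-tert-butyl-4-methylpyridine in CH2Cl2 at −60 °C then ionises the benzylic bromide, and the tethered ether ring closes by Friedel–Crafts alkylation to 16. No strong Lewis acid meets the epoxide or the aryl ether in this variant. The configuration at the brominated carbon is lost on ionisation, and the trans arrangement at C3/C4 is then expected from attack anti to the C3–O bond in the half-chair.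

Step 9 (Mitsunobu etherification). The alkoxyphosphonium ion sits on an electron-rich benzylic carbon and may leak into an SN1 pathway, which would scramble C2; C-alkylation of the ambident phenol may also compete. Fallback, from 7 back to 15: the ether is made first and the epoxide afterwards, so neither the Mitsunobu step nor the directed epoxidation is needed. Copper-catalysed enantioselective propargylic etherification of racemic acetate 7 with phenol 14 (CuOTf·½C6H6, chiral pybox ligand, iPr2NEt, through a copper allenylidene of monovalent copper; the ligand antipode chosen for the S product) should give (S)-1-({1-[3,4-bis(benzyloxy)phenyl]prop-2-yn-1-yl}oxy)-3,5-bis(benzyloxy)benzene F2 from both enantiomers of 7. Hydroboration with pinacolborane and Cp2Zr(H)Cl (cat.) gives (S,E)-2-{3-[3,4-bis(benzyloxy)phenyl]-3-[3,5-bis(benzyloxy)phenoxy]prop-1-en-1-yl}-4,4,5,5-tetramethyl-1,3,2-dioxaborolane F3. Suzuki coupling with iodide 4 under the conditions of step 7 gives (2R,3R)-3,5,7-tris(benzyloxy)-2-[3,4-bis(benzyloxy)phenyl]-8-{(S,E)-3-[3,4-bis(benzyloxy)phenyl]-3-[3,5-bis(benzyloxy)phenoxy]prop-1-en-1-yl}chroman-4-one F4. A reagent-controlled Shi-type dioxirane epoxidation then returns to 15; it would use the antipode of the fructose-derived ketone (by analogy with trans-β-methylstyrene), KHSO5 (as 2KHSO5·KHSO4·K2SO4) and K2CO3 buffer in MeCN–dimethoxymethane–H2O at 0 °C.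

Step 8 (directed epoxidation). The Lewis-acidic titanium alkoxide may open the forming oxirane at its electron-rich benzylic carbon, and oxygen transfer to the hindered alkene may be slow. Fallback, from 12 back to 13: the metal-alkoxide-directed oxygen transfer is replaced by a metal-free, reagent-controlled dioxirane epoxidation under basic buffer (the same ketone antipode, KHSO5 as 2KHSO5·KHSO4·K2SO4, K2CO3, MeCN–dimethoxymethane–H2O, 0 °C). The alkene face is then chosen by the catalyst, and the erythro relationship follows from that face and the fixed (R)-carbinol; no new compound is made on the way.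

**Further compounds**

F1 | step 10 | (2R,3R)-3,5,7-tris(benzyloxy)-2-[3,4-bis(benzyloxy)phenyl]-8-{(1R,2S,3R)-1-bromo-3-[3,5-bis(benzyloxy)phenoxy]-3-[3,4-bis(benzyloxy)phenyl]-2-hydroxypropyl}chroman-4-one | O=C1c2c(OCc5ccccc5)cc(OCc5ccccc5)c([C@@H](Br)[C@@H](O)[C@H](Oc4cc(OCc5ccccc5)cc(OCc5ccccc5)c4)c4ccc(OCc5ccccc5)c(OCc5ccccc5)c4)c2O[C@H](c2ccc(OCc5ccccc5)c(OCc5ccccc5)c2)[C@H]1OCc5ccccc5
F2 | step 9 | (S)-1-({1-[3,4-bis(benzyloxy)phenyl]prop-2-yn-1-yl}oxy)-3,5-bis(benzyloxy)benzene | C#C[C@H](Oc1cc(OCc2ccccc2)cc(OCc2ccccc2)c1)c1ccc(OCc2ccccc2)c(OCc2ccccc2)c1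
F3 | step 9 | (S,E)-2-{3-[3,4-bis(benzyloxy)phenyl]-3-[3,5-bis(benzyloxy)phenoxy]prop-1-en-1-yl}-4,4,5,5-tetramethyl-1,3,2-dioxaborolane | CC1(C)OB(/C=C/[C@H](Oc2cc(OCc3ccccc3)cc(OCc3ccccc3)c2)c2ccc(OCc3ccccc3)c(OCc3ccccc3)c2)OC1(C)C
F4 | step 9 | (2R,3R)-3,5,7-tris(benzyloxy)-2-[3,4-bis(benzyloxy)phenyl]-8-{(S,E)-3-[3,4-bis(benzyloxy)phenyl]-3-[3,5-bis(benzyloxy)phenoxy]prop-1-en-1-yl}chroman-4-one | O=C1c2c(OCc5ccccc5)cc(OCc5ccccc5)c(/C=C/[C@H](Oc4cc(OCc5ccccc5)cc(OCc5ccccc5)c4)c4ccc(OCc5ccccc5)c(OCc5ccccc5)c4)c2O[C@H](c2ccc(OCc5ccccc5)c(OCc5ccccc5)c2)[C@H]1OCc5ccccc5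
F0 | step 8 | none | none
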